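**Retrosynthetic overview**
1. Macrocycle last: the 19-membered ring is closed by ring-closing alkyne metathesis at C8≡C9 (not by lactonization); Z-selective semi-reduction of the enyne is the final step.
2. C11–C12: ligand-controlled Nozaki–Hiyama–Kishi coupling of a (Z)-C12 iodide with pent-3-ynal. C1–O19 ester and (2Z)-alkene: Still–Gennari union of a C19-bound phosphonate with the C3 aldehyde.
3. Oxolane (first ring): 2-deoxy-D-ribose supplies C14/C15; Paterson syn-aldol of the derived ethyl ketone with sorbaldehyde sets C18/C19; hemiketal reduction sets C17.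
4. Oxirane (second ring): Shi epoxidation of the distal diene alkene sets C22/C23.
5. C4: Evans syn-aldol with (E)-2-methylhex-2-en-4-ynal; C5 is carried as a silyl ether and oxidized after the union. Ring order: oxolane, oxirane, macrocycle.

Assumption: the target is numbered C1 (lactone C=O) to C24 (epoxide CH3), i.e. (2Z,4S,6E,8Z,11R,12Z,14R,15S,17R,18R,19R,20E,22R,23R), and these locants are used for all intermediates; (−)-Ipc2BOTf, the chiral sulfonamide ligand and the molybdenum alkylidyne leave no atoms in the target and are taken as available.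

**Step 1**
Reactants: 1 2-deoxy-D-ribose
Product: 2 2-deoxy-D-ribono-1,4-lactone
Conditions: Br2, H2O, rt, 4 d
Reagents that add atoms: none
Why: Bromine-water oxidation of the aldose hemiacetal (aldonolactone formation) gives the γ-lactone, with C14 (R) and C15 (S) taken unchanged from the chiral pool.

**Step 2**
Reactants: 2 2-deoxy-D-ribono-1,4-lactone
Product: 3 5-O-TBDPS-2-deoxy-D-ribono-1,4-lactone
Conditions: TBDPSCl, imidazole, DMF, 0 °C
Reagents that add atoms: tert-butyl(chloro)diphenylsilane CC(C)(C)[Si](Cl)(c1ccccc1)c1ccccc1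
Why: Silyl ether formation is selective for the unhindered primary hydroxyl, leaving the secondary C15 hydroxyl free for methylation.

**Step 3**
Reactants: 3 5-O-TBDPS-2-deoxy-D-ribono-1,4-lactone
Product: 4 3-O-methyl-5-O-TBDPS-2-deoxy-D-ribono-1,4-lactone
Conditions: MeI, Ag2O, 4 Å MS, CH2Cl2, 40 °C, dark
Reagents that add atoms: iodomethane CI
Why: Purdie methylation under non-basic Ag2O activation etherifies the C15 hydroxyl without β-elimination or epimerization of the lactone.

**Step 4**
Reactants: 4 3-O-methyl-5-O-TBDPS-2-deoxy-D-ribono-1,4-lactone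
Product: 5 (4S,5R)-5-(hydroxymethyl)-4-methoxyoxolan-2-one
Conditions: HF·pyridine, THF, 0 °C → rt
Reagents that add atoms: none
Why: Fluoride-driven Si–O cleavage (silyl ether deprotection) in an acidic medium frees the primary alcohol without acyl migration of the lactone.

**Step 5**
Reactants: 5 (4S,5R)-5-(hydroxymethyl)-4-methoxyoxolan-2-one
Product: 6 (2S,3S)-3-methoxy-5-oxooxolane-2-carbaldehyde
Conditions: Dess–Martin periodinane, CH2Cl2, 0 °C → rt; used crude
Reagents that add atoms: none
Why: Dess–Martin oxidation gives the α-alkoxy aldehyde under neutral conditions that neither epimerize C14 nor eliminate the β-methoxy group.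

**Step 6**
Reactants: 6 (2S,3S)-3-methoxy-5-oxooxolane-2-carbaldehyde
Product: 7 (4S,5R)-5-[(Z)-2-iodoprop-1-enyl]-4-methoxyoxolan-2-one
Conditions: EtPPh3I, n-BuLi, THF, 0 °C; I2, −78 °C; NaN(SiMe3)2, −20 °C; then 6, −78 → −20 °C
Reagents that add atoms: ethyltriphenylphosphonium iodide CC[P+](c1ccccc1)(c1ccccc1)c1ccccc1.[I-]; iodine II
Why: Stork–Zhao-type Wittig olefination with the non-stabilized α-iodo ylide goes through the kinetically favoured cis-oxaphosphetane to give the (Z)-iodoalkene (iodine cis to C14), which fixes the later 12Z geometry, and addition at −78 °C outruns enolization of the aldehyde.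

**Step 7**
Reactants: 7 (4S,5R)-5-[(Z)-2-iodoprop-1-enyl]-4-methoxyoxolan-2-one
Product: 8 (3S,4R,5Z)-4-hydroxy-6-iodo-N,3-dimethoxy-N-methylhept-5-enamide
Conditions: MeNH(OMe)·HCl, AlMe3, CH2Cl2, 0 °C → rt; used crude
Reagents that add atoms: N,O-dimethylhydroxylamine hydrochloride CNOC.Cl
Why: Weinreb aminolysis of the lactone by the aluminium amide opens the ring to the γ-hydroxy Weinreb amide without touching the stereocentres or the iodoalkene.

**Step 8**
Reactants: 8 (3S,4R,5Z)-4-hydroxy-6-iodo-N,3-dimethoxy-N-methylhept-5-enamide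
Product: 9 (3S,4R,5Z)-6-iodo-N,3-dimethoxy-N-methyl-4-(triethylsilyloxy)hept-5-enamide
Conditions: TESCl, imidazole, DMF, 0 °C
Reagents that add atoms: chlorotriethylsilane CC[Si](Cl)(CC)CC
Why: Silyl ether formation blocks the C14 hydroxyl so that relactonization is stopped and the later ketone stays open-chain for enolization.

**Step 9**
Reactants: 9 (3S,4R,5Z)-6-iodo-N,3-dimethoxy-N-methyl-4-(triethylsilyloxy)hept-5-enamide
Product: 10 (5S,6R,7Z)-8-iodo-5-methoxy-6-(triethylsilyloxy)non-7-en-3-one
Conditions: EtMgBr, THF, 0 °C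
Reagents that add atoms: ethylmagnesium bromide CC[Mg]Br
Why: Weinreb ketone synthesis stops at the ketone through the chelated tetrahedral intermediate, and the alkenyl iodide is inert to the Grignard reagent at 0 °C.

**Step 10**
Reactants: 10 (5S,6R,7Z)-8-iodo-5-methoxy-6-(triethylsilyloxy)non-7-en-3-one; 11 (2E,4E)-hexa-2,4-dienal
Product: 12 (2Z,4R,5S,8S,9R,10E,12E)-9-hydroxy-2-iodo-5-methoxy-8-methyl-4-(triethylsilyloxy)tetradeca-2,10,12-trien-7-one
Conditions: (−)-Ipc2BOTf, i-Pr2NEt, CH2Cl2, −78 °C; then 11, −78 → −20 °C; H2O2, pH 7 buffer, MeOH, 0 °C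
Reagents that add atoms: none
Why: Paterson aldol in which the bulky boron triflate enolizes the unhindered ethyl side to the Z-enol borinate, the chair Zimmerman–Traxler transition state gives the 18,19-syn relationship, and the Ipc ligands direct attack to the Si face of the dienal (reagent control) to set C18 and C19.

**Step 11**
Reactants: 12 syn-aldol adduct
Product: 13 (4S,5R)-2-[(2S,3R,4E,6E)-3-hydroxyocta-4,6-dien-2-yl]-5-[(Z)-2-iodoprop-1-enyl]-4-methoxyoxolan-2-ol (anomer mixture)
Conditions: HF·pyridine, pyridine, THF, 0 °C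
Reagents that add atoms: none
Why: Selective cleavage of the triethylsilyl ether (silyl deprotection) lets the C14 hydroxyl close onto the C17 ketone as the five-membered hemiketal without retro-aldol or epimerization at C18.

**Step 12**
Reactants: 13 hemiketal
Product: 14 (2S,3R,4E,6E)-2-{(2R,4S,5R)-5-[(Z)-2-iodoprop-1-enyl]-4-methoxyoxolan-2-yl}octa-4,6-dien-3-ol
Conditions: Et3SiH, BF3·OEt2, CH2Cl2/MeCN, −78 → −40 °C
Reagents that add atoms: none
Why: Reductive etherification in which BF3 ionizes the hemiketal to the cyclic oxocarbenium ion and Et3SiH adds on the inside face of the envelope, cis to the pseudoaxial C15 methoxy group, so that C18 ends up cis to C13 (17R, 2,5-cis oxolane) as in β-C-glycoside formation from 2-deoxyribofuranosyl hemiketals.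

**Step 13**
Reactants: 15 bis(2,2,2-trifluoroethyl) phosphite; 16 tert-butyl 2-bromopropanoate
Product: 17 tert-butyl 2-[bis(2,2,2-trifluoroethoxy)phosphoryl]propanoate
Conditions: NaH, THF, 0 °C → rt
Reagents that add atoms: none
Why: Michaelis–Becker alkylation in which the sodium phosphite displaces the activated α-bromide (SN2) to give the Still–Gennari-type phosphonate, whose racemic centre is lost in the later olefination.

**Step 14**
Reactants: 17 tert-butyl 2-[bis(2,2,2-trifluoroethoxy)phosphoryl]propanoate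
Product: 18 2-[bis(2,2,2-trifluoroethoxy)phosphoryl]propanoic acid
Conditions: CF3CO2H, CH2Cl2, rt
Reagents that add atoms: none
Why: Acidolysis of the tert-butyl ester (loss of isobutene) frees the acid without the base that would cleave the trifluoroethyl phosphonate esters.

**Step 15**
Reactants: 14 oxolane dienol; 18 2-[bis(2,2,2-trifluoroethoxy)phosphoryl]propanoic acid
Product: 19 O19 ester of 14 with acid 18 (epimers at the phosphonate carbon)
Conditions: DCC, DMAP (cat.), CH2Cl2, 0 °C → rt
Reagents that add atoms: none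
Why: Steglich esterification acylates the hindered C19 hydroxyl under neutral carbodiimide activation, installs the olefination handle and deactivates the neighbouring C20=C21 alkene toward electrophilic oxidants.

**Step 16**
Reactants: 19 dienyl phosphonopropanoate
Product: 20 (22R,23R)-epoxide of 19
Conditions: D-fructose-derived Shi ketone (0.5 equiv), KHSO5 (as 2KHSO5·KHSO4·K2SO4), NaHCO3 buffer (pH 8), MeCN/CH2(OMe)2/H2O, 0 °C
Reagents that add atoms: potassium peroxymonosulfate [K+].[O-]S(=O)(=O)OO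
Why: Shi asymmetric epoxidation in which the chiral dioxirane attacks only the electron-rich distal (E)-alkene of the diene through the spiro transition state, the D-fructose-derived ketone giving the (22R,23R)-trans-epoxide under catalyst control while the acyloxy-deactivated C20=C21 bond and the iodoalkene stay intact.

**Step 17**
Reactants: 21 but-2-yn-1-ol; 22 2-(triphenylphosphoranylidene)propanal
Product: 24 (E)-2-methylhex-2-en-4-ynal, via but-2-ynal 23 (not isolated)
Conditions: MnO2, CHCl3, reflux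
Reagents that add atoms: none
Why: Tandem MnO2 oxidation–Wittig reaction traps the volatile ynal in situ with the stabilized ylide, which gives the (E)-trisubstituted enal (the later 6E alkene) under thermodynamic control.

**Step 18**
Reactants: 24 (E)-2-methylhex-2-en-4-ynal; 25 (R)-4-benzyl-3-propanoyloxazolidin-2-one
Product: 26 (4R)-4-benzyl-3-[(2R,3R,4E)-3-hydroxy-2,4-dimethyloct-4-en-6-ynoyl]oxazolidin-2-one
Conditions: Bu2BOTf, i-Pr2NEt, CH2Cl2, 0 °C; then 24, −78 → 0 °C; H2O2, pH 7 buffer, MeOH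
Reagents that add atoms: none
Why: Evans syn-aldol through the Z-boron enolate and a chair Zimmerman–Traxler transition state with the auxiliary dipole opposed, which sets the C4 methyl centre (and a disposable C5 carbinol) with high auxiliary control.

**Step 19**
Reactants: 26 Evans aldol adduct
Product: 27 (4R)-4-benzyl-3-[(2R,3R,4E)-2,4-dimethyl-3-(triethylsilyloxy)oct-4-en-6-ynoyl]oxazolidin-2-one
Conditions: TESOTf, 2,6-lutidine, CH2Cl2, −78 °C
Reagents that add atoms: triethylsilyl trifluoromethanesulfonate CC[Si](CC)(CC)OS(=O)(=O)C(F)(F)F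
Why: Silyl ether formation protects the C5 carbinol, which blocks retro-aldol now and lactonization onto the later Z-enoate.

**Step 20**
Reactants: 27 silylated aldol adduct
Product: 28 (2S,3R,4E)-2,4-dimethyl-3-(triethylsilyloxy)oct-4-en-6-yn-1-ol
Conditions: LiBH4, MeOH (1 equiv), Et2O, 0 °C
Reagents that add atoms: none
Why: Reductive cleavage of the imide by borohydride releases the primary alcohol and the recoverable auxiliary without epimerizing C4.

**Step 21**
Reactants: 28 (2S,3R,4E)-2,4-dimethyl-3-(triethylsilyloxy)oct-4-en-6-yn-1-ol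
Product: 29 (2R,3R,4E)-2,4-dimethyl-3-(triethylsilyloxy)oct-4-en-6-ynal
Conditions: Dess–Martin periodinane, pyridine, CH2Cl2, 0 °C
Reagents that add atoms: none
Why: Dess–Martin oxidation gives the α-chiral aldehyde under buffered neutral conditions that leave C4 intact.

**Step 22**
Reactants: 20 epoxy phosphonate; 29 (2R,3R,4E)-2,4-dimethyl-3-(triethylsilyloxy)oct-4-en-6-ynal
Product: 30 O19 ester of the C12–C24 epoxy iodide with (2Z,4S,5R,6E)-2,4,6-trimethyl-5-(triethylsilyloxy)deca-2,6-dien-8-ynoic acid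
Conditions: KN(SiMe3)2, 18-crown-6, THF, −78 °C; then 29, −78 °C
Reagents that add atoms: none
Why: Still–Gennari olefination in which the dissociated potassium phosphonate adds irreversibly and the electron-poor phosphonate eliminates fast, which gives the (2Z)-α-methyl enoate and joins the fragments without esterifying an isomerization-prone Z-enoic acid.

**Step 23**
Reactants: 30 silyl ether seco-ester
Product: 31 C5 alcohol of 30 [(4S,5R)-5-hydroxy]
Conditions: HF·pyridine, pyridine, THF, 0 °C; used at once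
Reagents that add atoms: none
Why: Buffered fluoride cleaves the secondary triethylsilyl ether (silyl deprotection) without opening the vinyl epoxide, and the δ-hydroxy (Z)-enoate is carried on immediately to forestall translactonization.

**Step 24**
Reactants: 31 C5 alcohol
Product: 32 O19 ester of the C12–C24 epoxy iodide with (2Z,4S,6E)-2,4,6-trimethyl-5-oxodeca-2,6-dien-8-ynoic acid
Conditions: Dess–Martin periodinane, pyridine, CH2Cl2, 0 °C
Reagents that add atoms: none
Why: Dess–Martin oxidation of the allylic carbinol gives the C5 ketone under buffered conditions mild enough that the now doubly activated C4 centre is not epimerized.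

**Step 25**
Reactants: 33 pent-3-yn-1-ol
Product: 34 pent-3-ynal
Conditions: Dess–Martin periodinane, CH2Cl2, 0 °C; solution used at once
Reagents that add atoms: none
Why: Dess–Martin oxidation gives the β,γ-alkynyl aldehyde without base, and immediate use avoids its isomerization to the allenal.

**Step 26**
Reactants: 32 ketone iodide; 34 pent-3-ynal
Product: 35 (11R)-seco-diyne (32 with iodine replaced by the (R)-1-hydroxypent-3-ynyl group)
Conditions: CrCl2, NiCl2 (cat.), Kishi oxazoline–sulfonamide ligand (enantiomer for Si-face addition), Et3N, THF, rt; 34 (3 equiv)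
Reagents that add atoms: none
Why: Asymmetric Nozaki–Hiyama–Kishi coupling in which zerovalent nickel inserts into the C–I bond, transmetallation gives the alkenylchromium with retention of the Z geometry, and the ligand-bound trivalent chromium delivers it to the Si face of the aldehyde to set 11R while the ketone, ester and epoxide are not attacked.

**Step 27**
Reactants: 35 (11R)-seco-diyne
Product: 36 8,9-didehydro macrocycle (19-membered cycloalkyne with C8≡C9)
Conditions: Mo(≡CC6H4OMe-4)(OSiPh3)3 (20 mol %), 5 Å MS, toluene (2 mM), rt → 60 °C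
Reagents that add atoms: none
Why: Ring-closing alkyne metathesis in which the molybdenum alkylidyne exchanges the two methyl-capped alkynes through metallacyclobutadienes, with capture of but-2-yne by the sieves driving closure of the 19-membered ring while the alkenes, ketone, epoxide and hindered alcohol are left alone.

**Step 28**
Reactants: 36 8,9-didehydro macrocycle
Product: 37 target CNP0117824.1
Conditions: Zn dust activated with Cu(OAc)2 and AgNO3, MeOH/H2O (1:1), rt
Reagents that add atoms: none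
Why: Z-selective semi-reduction of the conjugated enyne on the zinc surface (Boland reduction) adds two hydrogens cis to give the 8Z alkene of the (6E,8Z)-dienone without over-reduction, under neutral conditions that spare C4, the epoxide and the other alkenes.

**Compound list**
1 | 2-deoxy-D-ribose | O=CC[C@H](O)[C@H](O)CO | starting material
2 | 2-deoxy-D-ribono-1,4-lactone, (4S,5R)-4-hydroxy-5-(hydroxymethyl)oxolan-2-one | O[C@H]1CC(=O)O[C@@H]1CO | intermediate
3 | 5-O-TBDPS-2-deoxy-D-ribono-1,4-lactone | O[C@H]1CC(=O)O[C@@H]1CO[Si](c2ccccc2)(c3ccccc3)C(C)(C)C | intermediate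
4 | 3-O-methyl-5-O-TBDPS-2-deoxy-D-ribono-1,4-lactone | CO[C@H]1CC(=O)O[C@@H]1CO[Si](c2ccccc2)(c3ccccc3)C(C)(C)C | intermediate
5 | (4S,5R)-5-(hydroxymethyl)-4-methoxyoxolan-2-one | CO[C@H]1CC(=O)O[C@@H]1CO | intermediate
6 | (2S,3S)-3-methoxy-5-oxooxolane-2-carbaldehyde | CO[C@H]1CC(=O)O[C@@H]1C=O | intermediate
7 | (4S,5R)-5-[(Z)-2-iodoprop-1-enyl]-4-methoxyoxolan-2-one | CO[C@H]1CC(=O)O[C@@H]1/C=C(/C)I | intermediate
8 | (3S,4R,5Z)-4-hydroxy-6-iodo-N,3-dimethoxy-N-methylhept-5-enamide | CO[C@H]([C@H](O)/C=C(/C)I)CC(=O)N(C)OC | intermediate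
9 | (3S,4R,5Z)-6-iodo-N,3-dimethoxy-N-methyl-4-(triethylsilyloxy)hept-5-enamide | CO[C@H]([C@H](O[Si](CC)(CC)CC)/C=C(/C)I)CC(=O)N(C)OC | intermediate
10 | (5S,6R,7Z)-8-iodo-5-methoxy-6-(triethylsilyloxy)non-7-en-3-one (C12–C18 ethyl ketone) | CO[C@H]([C@H](O[Si](CC)(CC)CC)/C=C(/C)I)CC(=O)CC | intermediate
11 | (2E,4E)-hexa-2,4-dienal (sorbaldehyde) | C/C=C/C=C/C=O | starting material
12 | (2Z,4R,5S,8S,9R,10E,12E)-9-hydroxy-2-iodo-5-methoxy-8-methyl-4-(triethylsilyloxy)tetradeca-2,10,12-trien-7-one | CO[C@H]([C@H](O[Si](CC)(CC)CC)/C=C(/C)I)CC(=O)[C@@H](C)[C@H](O)/C=C/C=C/C | intermediate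
13 | (4S,5R)-2-[(2S,3R,4E,6E)-3-hydroxyocta-4,6-dien-2-yl]-5-[(Z)-2-iodoprop-1-enyl]-4-methoxyoxolan-2-ol (C17 anomers) | CO[C@H]1CC(O)([C@@H](C)[C@H](O)/C=C/C=C/C)O[C@@H]1/C=C(/C)I | intermediate
14 | (2S,3R,4E,6E)-2-{(2R,4S,5R)-5-[(Z)-2-iodoprop-1-enyl]-4-methoxyoxolan-2-yl}octa-4,6-dien-3-ol | CO[C@H]1C[C@H]([C@@H](C)[C@H](O)/C=C/C=C/C)O[C@@H]1/C=C(/C)I | intermediate
15 | bis(2,2,2-trifluoroethyl) phosphite | O=[PH](OCC(F)(F)F)OCC(F)(F)F | starting material
16 | tert-butyl 2-bromopropanoate (racemic) | CC(Br)C(=O)OC(C)(C)C | starting material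
17 | tert-butyl 2-[bis(2,2,2-trifluoroethoxy)phosphoryl]propanoate (racemic) | CC(C(=O)OC(C)(C)C)P(=O)(OCC(F)(F)F)OCC(F)(F)F | intermediate
18 | 2-[bis(2,2,2-trifluoroethoxy)phosphoryl]propanoic acid (racemic) | CC(C(=O)O)P(=O)(OCC(F)(F)F)OCC(F)(F)F | intermediate
19 | O19 2-[bis(2,2,2-trifluoroethoxy)phosphoryl]propanoate of 14 (14R,15S,17R,18R,19R; phosphonate carbon unassigned) | CO[C@H]1C[C@H]([C@@H](C)[C@H](OC(=O)C(C)P(=O)(OCC(F)(F)F)OCC(F)(F)F)/C=C/C=C/C)O[C@@H]1/C=C(/C)I | intermediate
20 | (22R,23R)-22,23-epoxide of 19 (north fragment) | CO[C@H]1C[C@H]([C@@H](C)[C@H](OC(=O)C(C)P(=O)(OCC(F)(F)F)OCC(F)(F)F)/C=C/[C@H]2O[C@@H]2C)O[C@@H]1/C=C(/C)I | intermediate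
21 | but-2-yn-1-ol | CC#CCO | starting material
22 | 2-(triphenylphosphoranylidene)propanal | CC(C=O)=P(c1ccccc1)(c1ccccc1)c1ccccc1 | starting material
23 | but-2-ynal (not isolated) | CC#CC=O | intermediate
24 | (E)-2-methylhex-2-en-4-ynal | CC#C/C=C(\C)C=O | intermediate
25 | (R)-4-benzyl-3-propanoyloxazolidin-2-one | CCC(=O)N1[C@H](Cc2ccccc2)COC1=O | starting material
26 | (4R)-4-benzyl-3-[(2R,3R,4E)-3-hydroxy-2,4-dimethyloct-4-en-6-ynoyl]oxazolidin-2-one | O=C1OC[C@@H](Cc2ccccc2)N1C(=O)[C@H](C)[C@@H](O)/C(C)=C/C#CC | intermediate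
27 | (4R)-4-benzyl-3-[(2R,3R,4E)-2,4-dimethyl-3-(triethylsilyloxy)oct-4-en-6-ynoyl]oxazolidin-2-one | O=C1OC[C@@H](Cc2ccccc2)N1C(=O)[C@H](C)[C@@H](O[Si](CC)(CC)CC)/C(C)=C/C#CC | intermediate
28 | (2S,3R,4E)-2,4-dimethyl-3-(triethylsilyloxy)oct-4-en-6-yn-1-ol | OC[C@H](C)[C@@H](O[Si](CC)(CC)CC)/C(C)=C/C#CC | intermediate
29 | (2R,3R,4E)-2,4-dimethyl-3-(triethylsilyloxy)oct-4-en-6-ynal (south fragment) | O=C[C@H](C)[C@@H](O[Si](CC)(CC)CC)/C(C)=C/C#CC | intermediate
30 | (2Z,4S,5R,6E)-2,4,6-trimethyl-5-(triethylsilyloxy)deca-2,6-dien-8-ynoate of the C12–C24 epoxy iodide (O19 ester) | CO[C@H]1C[C@H]([C@@H](C)[C@H](OC(=O)/C(C)=C\[C@H](C)[C@@H](O[Si](CC)(CC)CC)/C(C)=C/C#CC)/C=C/[C@H]2O[C@@H]2C)O[C@@H]1/C=C(/C)I | intermediate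
31 | C5 alcohol of 30 (4S,5R) | CO[C@H]1C[C@H]([C@@H](C)[C@H](OC(=O)/C(C)=C\[C@H](C)[C@@H](O)/C(C)=C/C#CC)/C=C/[C@H]2O[C@@H]2C)O[C@@H]1/C=C(/C)I | intermediate
32 | C5 ketone (2Z,4S,6E)-2,4,6-trimethyl-5-oxodeca-2,6-dien-8-ynoate of the C12–C24 epoxy iodide | CO[C@H]1C[C@H]([C@@H](C)[C@H](OC(=O)/C(C)=C\[C@H](C)C(=O)/C(C)=C/C#CC)/C=C/[C@H]2O[C@@H]2C)O[C@@H]1/C=C(/C)I | intermediate
33 | pent-3-yn-1-ol | CC#CCCO | starting material
34 | pent-3-ynal | CC#CCC=O | intermediate
35 | (11R)-seco-diyne (C8 and C9 alkynes each methyl-capped) | CO[C@H]1C[C@H]([C@@H](C)[C@H](OC(=O)/C(C)=C\[C@H](C)C(=O)/C(C)=C/C#CC)/C=C/[C@H]2O[C@@H]2C)O[C@@H]1/C=C(/C)[C@H](O)CC#CC | intermediate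
36 | 8,9-didehydro target (19-membered cycloalkyne, 2Z,6E,12Z) | CO[C@H]1C[C@H]2O[C@@H]1/C=C(/C)[C@H](O)CC#C\C=C(/C)C(=O)[C@@H](C)/C=C(/C)C(=O)O[C@H](/C=C/[C@H]1O[C@@H]1C)[C@@H]2C | intermediate
37 | CNP0117824.1 (2Z,4S,6E,8Z,11R,12Z,14R,15S,17R,18R,19R,20E,22R,23R) | CO[C@H]1C[C@H]2O[C@@H]1/C=C(/C)[C@H](O)C/C=C\C=C(/C)C(=O)[C@@H](C)/C=C(/C)C(=O)O[C@H](/C=C/[C@H]1O[C@@H]1C)[C@@H]2C | target

**Step count and risk**

Total: 28 steps (north line 1–12, 15, 16; phosphonate acid 13–14; south aldehyde 17–21; ynal 25; union and endgame 22–24, 26–28). Longest linear sequence: 20 steps from 2-deoxy-D-ribose (steps 1–12, 15, 16, 22–24, 26–28).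

The three steps most likely to fail are 23, 26 and 27.

Step 23: the free δ-hydroxy (Z)-enoate 31 can translactonize to a six-membered lactone with loss of the C19 alcohol, and HF may open the vinyl epoxide. The fallback sets out from 30 and comes back to the route at 32. It drops the separate deprotection and treats 30 with o-iodoxybenzoic acid in DMSO at rt, which cleaves the triethylsilyl ether oxidatively and oxidizes alcohol 31 in the same flask as it is released. No hydroxy ester is handled, no fluoride is used, and no new compound is made (F0).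

Step 26: ynal 34 isomerizes easily, and ligand control at C11 is asked for late, on a substrate with an epimerizable ketone. The fallback sets out from 20 and comes back to the route at 35. It moves the C11–C12 bond formation to the fragment stage and carries the carbinol protected. The same chromium/nickel coupling of 20 with 34 gives the (11R)-homopropargylic alcohol F1, whose C11 epimers can be separated on this small fragment. TBSCl and imidazole give the tert-butyldimethylsilyl ether F2. Still–Gennari olefination with 29 gives the doubly silylated seco-diyne F3. Buffered HF·pyridine at 0 °C removes only the triethylsilyl group to give the C5 alcohol F4, and Dess–Martin oxidation gives the C5 ketone F5. HF·pyridine/pyridine at rt then removes the remaining silyl group and delivers 35.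

Step 27: the free C11 hydroxyl can exchange with the silanolate ligands of the molybdenum alkylidyne and stall the ring closure. The fallback sets out from 35 and comes back to the route at 36. It runs the metathesis on an aprotic substrate: TESCl and imidazole (no triflate, to avoid enol silylation at C4) give the C11 triethylsilyl ether F6, ring-closing alkyne metathesis under the same conditions gives the macrocyclic silyl ether F7, and buffered HF·pyridine at 0 °C releases 36.

**Further compounds**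
F0 | step 23 | none | none
F1 | step 26 | (11R)-homopropargylic alcohol of the north fragment (20 with iodine replaced by the (R)-1-hydroxypent-3-ynyl group) | CO[C@H]1C[C@H]([C@@H](C)[C@H](OC(=O)C(C)P(=O)(OCC(F)(F)F)OCC(F)(F)F)/C=C/[C@H]2O[C@@H]2C)O[C@@H]1/C=C(/C)[C@H](O)CC#CC
F2 | step 26 | 11-O-tert-butyldimethylsilyl ether of F1 | CO[C@H]1C[C@H]([C@@H](C)[C@H](OC(=O)C(C)P(=O)(OCC(F)(F)F)OCC(F)(F)F)/C=C/[C@H]2O[C@@H]2C)O[C@@H]1/C=C(/C)[C@H](O[Si](C)(C)C(C)(C)C)CC#CC
F3 | step 26 | 5-O-triethylsilyl 11-O-tert-butyldimethylsilyl seco-diyne (2Z,4S,5R,6E,11R) | CO[C@H]1C[C@H]([C@@H](C)[C@H](OC(=O)/C(C)=C\[C@H](C)[C@@H](O[Si](CC)(CC)CC)/C(C)=C/C#CC)/C=C/[C@H]2O[C@@H]2C)O[C@@H]1/C=C(/C)[C@H](O[Si](C)(C)C(C)(C)C)CC#CC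
F4 | step 26 | C5 alcohol of F3 (11-O-TBS) | CO[C@H]1C[C@H]([C@@H](C)[C@H](OC(=O)/C(C)=C\[C@H](C)[C@@H](O)/C(C)=C/C#CC)/C=C/[C@H]2O[C@@H]2C)O[C@@H]1/C=C(/C)[C@H](O[Si](C)(C)C(C)(C)C)CC#CC
F5 | step 26 | C5 ketone, 11-O-tert-butyldimethylsilyl ether of 35 | CO[C@H]1C[C@H]([C@@H](C)[C@H](OC(=O)/C(C)=C\[C@H](C)C(=O)/C(C)=C/C#CC)/C=C/[C@H]2O[C@@H]2C)O[C@@H]1/C=C(/C)[C@H](O[Si](C)(C)C(C)(C)C)CC#CC
F6 | step 27 | 11-O-triethylsilyl ether of 35 | CO[C@H]1C[C@H]([C@@H](C)[C@H](OC(=O)/C(C)=C\[C@H](C)C(=O)/C(C)=C/C#CC)/C=C/[C@H]2O[C@@H]2C)O[C@@H]1/C=C(/C)[C@H](O[Si](CC)(CC)CC)CC#CC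
F7 | step 27 | 11-O-triethylsilyl ether of 36 | CO[C@H]1C[C@H]2O[C@@H]1/C=C(/C)[C@H](O[Si](CC)(CC)CC)CC#C\C=C(/C)C(=O)[C@@H](C)/C=C(/C)C(=O)O[C@H](/C=C/[C@H]1O[C@@H]1C)[C@@H]2C
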